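**Strategy**

1. Target 28 is cut at benzofuran C3–C2 and at C1–C2 of the 3,7-dioxabicyclo[3.3.0]octane (C1, C2, O3, C4, C5, C6, O7, C8), after C8H2 is taken back to a lactone carbonyl, the C3 hydroxymethyl to a tert-butyl ester and both phenols to benzyl ethers. Further cuts are the C4–O3 ether, the aryl–CH2CO2t-Bu bond, the C5–C6 aldol bond and the phenol ether.
2. Enabling feature: benzofuran C2 and bicycle C2 are ArCH(O) carbons lying 1,5 to a carbon that can carry a diazo group (benzofuran C3; C1 next to the C8 carbonyl). Each aryl group is cis to the carbon branch on that neighbour (C2 aryl cis to C3–CH2OH; both aryls endo), which is the kinetic imprint of carbenoid insertion into an ArCH2–O bond.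
3. Forward order: the γ-lactone (C5, C6, O7, C8, C1; later ring 2) arises by anti-aldol and lactonisation, then the ether and arylacetate arms are attached. One operation closes the dihydrofuran ring of the benzofuran and tetrahydrofuran ring 1; the lactone is then reduced and re-closed at primary C8 as ring 2, the ester reduced and the benzyl groups removed.
4. Stereochemistry: C5/C6 come from the auxiliary-controlled anti-aldol, C1 from C5 through the forced cis fusion, and C2 from the endo-selective insertion. Benzofuran C2/C3 are cis from the insertion and their absolute sense comes from the chiral dirhodium carboxylate. C6 is kept because ring 2 closes by displacement at C8.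

Key step: step 13

Abbreviations: BMB = 4-(benzyloxy)-3-methoxybenzyl; BMP = 4-(benzyloxy)-3-methoxyphenyl; ArBr = 3-bromo-5-methoxy-4-(BMB-oxy)phenyl.

Assumption: the (4S)-benzyl auxiliary is taken to give the (3R,4S) anti-aldol through the chelated magnesium (Z)-enolate, and Rh2(R-PTTL)4 is taken to give the (2S,3R) cis-dihydrobenzofuran ester; if either sense were the reverse, the mirror-image auxiliary or ligand would be used with no other change.

**Route**

Step 1
Reactants: 1 5-bromovanillin; 2 [4-(benzyloxy)-3-methoxyphenyl]methanol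
Product: 3 3-bromo-4-(BMB-oxy)-5-methoxybenzaldehyde
Conditions: PPh3, diisopropyl azodicarboxylate, THF, 0 to 23 °C
Reagents that add atoms: none
Why: Mitsunobu etherification, in which the acidic phenol of 1 (para-formyl, ortho-bromo) displaces the alkoxyphosphonium ion of the primary benzylic alcohol 2, so the ether forms without a labile dialkoxybenzyl halide and without touching the aldehyde.

Step 2
Reactants: 4 (4S)-4-benzyl-1,3-oxazolidin-2-one; 5 methyl 4-chloro-4-oxobutanoate
Product: 7 methyl 4-[(4S)-4-benzyl-2-oxo-1,3-oxazolidin-3-yl]-4-oxobutanoate, via lithium oxazolidinide 6 (not isolated)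
Conditions: n-BuLi, THF, −78 °C; then 5, −78 to 0 °C
Reagents that add atoms: n-butyllithium [Li]CCCC (lithium only in 6; none stays in 7)
Why: N-acylation of the lithiated oxazolidinone by the acid chloride (standard auxiliary loading), the acid chloride being far more electrophilic than the methyl ester.

Step 3
Reactants: 3 3-bromo-4-(BMB-oxy)-5-methoxybenzaldehyde; 7 methyl 4-[(4S)-4-benzyl-2-oxo-1,3-oxazolidin-3-yl]-4-oxobutanoate
Product: 8 methyl (3R,4S)-3-{[(4S)-4-benzyl-2-oxo-1,3-oxazolidin-3-yl]carbonyl}-4-ArBr-4-[(trimethylsilyl)oxy]butanoate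
Conditions: MgCl2 (0.2 equiv), Et3N, Me3SiCl, EtOAc, 23 °C
Reagents that add atoms: chlorotrimethylsilane C[Si](C)(C)Cl
Why: Evans-type MgCl2-catalysed direct anti-aldol reaction, in which Et3N enolises only the magnesium-chelated imide, the chelated (Z)-enolate adds to the non-enolisable aldehyde through a boat-like transition state that gives the anti pair, silylation of the aldolate turns the catalyst over, and the benzyl group of the auxiliary blocks one enolate face so that C3 is set R and C4 S.

Step 4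
Reactants: 8 methyl (3R,4S)-3-{[(4S)-4-benzyl-2-oxo-1,3-oxazolidin-3-yl]carbonyl}-4-ArBr-4-[(trimethylsilyl)oxy]butanoate
Product: 10 (4S)-4-benzyl-3-{[(2S,3R)-2-ArBr-5-oxooxolan-3-yl]carbonyl}-1,3-oxazolidin-2-one (cis-lactone), via free hydroxy ester 9 (not isolated)
Conditions: pyridinium p-toluenesulfonate (0.1 equiv), MeOH, 23 °C; then PhMe, 50 °C
Reagents that add atoms: none
Why: acid-catalysed methanolysis of the trimethylsilyl ether followed by lactonisation (intramolecular transesterification, 5-exo-trig) of the freed benzylic hydroxyl onto the methyl ester, which turns the anti-aldol pair into the cis-lactone without breaking a bond at either stereocentre, under acid mild enough for the dialkoxybenzyl aryl ether.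

Step 5
Reactants: 10 (4S)-4-benzyl-3-{[(2S,3R)-2-ArBr-5-oxooxolan-3-yl]carbonyl}-1,3-oxazolidin-2-one
Product: 12 (2S,3R)-2-ArBr-5-oxooxolane-3-carboxylic acid, via lactone peroxy acid 11 (not isolated)
Conditions: LiOH, H2O2, THF/H2O (3:1), 0 °C; aq Na2SO3; 1 M HCl to pH 3 at 0 °C
Reagents that add atoms: hydrogen peroxide OO (one oxygen, as LiOOH)
Why: hydroperoxide cleavage of the N-acyloxazolidinone, in which LiOOH attacks the exocyclic imide carbonyl selectively and faster than C3 is enolised, sulfite reduces the peracid, and any lactone opened by hydroxide re-closes on acidification, so both stereocentres are kept.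

Step 6
Reactants: 12 (2S,3R)-2-ArBr-5-oxooxolane-3-carboxylic acid
Product: 13 (4S,5S)-5-ArBr-4-(hydroxymethyl)oxolan-2-one
Conditions: BH3·SMe2, THF, 0 to 23 °C; MeOH quench, neutral work-up
Reagents that add atoms: none
Why: chemoselective borane reduction of a carboxylic acid (through the acyloxyborane) in the presence of the γ-lactone, aryl bromide and ethers, with neutral work-up so that the cis-hydroxymethyl lactone does not translactonise.

Step 7
Reactants: 2 [4-(benzyloxy)-3-methoxyphenyl]methanol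
Product: 14 BMB 2,2,2-trichloroacetimidate
Conditions: Cl3CCN, DBU (0.1 equiv), CH2Cl2, 0 °C; used fresh
Reagents that add atoms: trichloroacetonitrile ClC(Cl)(Cl)C#N
Why: base-catalysed addition of the benzylic alkoxide to trichloroacetonitrile (trichloroacetimidate formation).

Step 8
Reactants: 13 (4S,5S)-5-ArBr-4-(hydroxymethyl)oxolan-2-one; 14 BMB 2,2,2-trichloroacetimidate
Product: 15 (4S,5S)-5-ArBr-4-[(BMB-oxy)methyl]oxolan-2-one
Conditions: La(OTf)3 (0.05 equiv), PhMe, 23 °C, directly on freshly made 13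
Reagents that add atoms: none
Why: Lewis acid-catalysed trichloroacetimidate benzylation, in which the electron-rich imidate ionises under very mild catalysis and is captured by the primary hydroxyl quickly enough that the lactone neither translactonises nor loses its aryl benzyl ether.

Step 9
Reactants: 16 tert-butyl bromoacetate
Product: 17 (2-tert-butoxy-2-oxoethyl)zinc bromide (titrated THF solution)
Conditions: Zn dust (activated with Me3SiCl and 1,2-dibromoethane), THF, 23 to 40 °C
Reagents that add atoms: zinc [Zn]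
Why: oxidative insertion of activated zinc into the C–Br bond (Reformatsky reagent formation).

Step 10
Reactants: 15 (4S,5S)-5-ArBr-4-[(BMB-oxy)methyl]oxolan-2-one; 17 (2-tert-butoxy-2-oxoethyl)zinc bromide
Product: 18 tert-butyl 2-{3-methoxy-2-(BMB-oxy)-5-[(2S,3S)-3-[(BMB-oxy)methyl]-5-oxooxolan-2-yl]phenyl}acetate
Conditions: Pd(dba)2 (2 mol %), (C5Ph5)Fe[C5H4P(t-Bu)2] (Q-Phos, 2 mol %), THF, 23 °C
Reagents that add atoms: none
Why: palladium-catalysed α-arylation of a zinc ester enolate (Reformatsky reagent cross-coupling) by oxidative addition of zerovalent palladium into the aryl bromide, transmetalation and reductive elimination, the weakly basic zinc enolate leaving the lactone and its stereocentres alone.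

Step 11
Reactants: 18 tert-butyl 2-{3-methoxy-2-(BMB-oxy)-5-[(2S,3S)-3-[(BMB-oxy)methyl]-5-oxooxolan-2-yl]phenyl}acetate
Product: 19 tert-butyl 2-diazo-2-{3-methoxy-2-(BMB-oxy)-5-[(2S,3S)-3-[(BMB-oxy)methyl]-5-oxooxolan-2-yl]phenyl}acetate
Conditions: 4-acetamidobenzenesulfonyl azide, DBU, MeCN, 0 to 23 °C
Reagents that add atoms: 4-acetamidobenzenesulfonyl azide CC(=O)Nc1ccc(cc1)S(=O)(=O)N=[N+]=[N-]
Why: Regitz diazo transfer, in which DBU deprotonates only the benzylic arylacetate CH2 (several pKa units more acidic than the lactone α-CH2) and the enolate takes N2 from the sulfonyl azide.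

Step 12
Reactants: 19 tert-butyl 2-diazo-2-{3-methoxy-2-(BMB-oxy)-5-[(2S,3S)-3-[(BMB-oxy)methyl]-5-oxooxolan-2-yl]phenyl}acetate
Product: 21 tert-butyl 2-diazo-2-{5-[(2S,3S)-4-diazo-3-[(BMB-oxy)methyl]-5-oxooxolan-2-yl]-3-methoxy-2-(BMB-oxy)phenyl}acetate, via trifluoroacetyl lactone 20 (not isolated)
Conditions: LiN(SiMe3)2, THF, −78 °C; CF3CO2CH2CF3, −78 °C; aq NH4Cl; then MsN3, Et3N, H2O (1 equiv), MeCN, 23 °C
Reagents that add atoms: methanesulfonyl azide CS(=O)(=O)N=[N+]=[N-] (two nitrogen atoms); 2,2,2-trifluoroethyl trifluoroacetate O=C(OCC(F)(F)F)C(F)(F)F (trifluoroacetyl group in 20 only)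
Why: deacylative (detrifluoroacetylative) diazo transfer, in which the amide base enolises only the lactone because the arylacetate carbon is already blocked as diazo, Claisen-type trifluoroacetylation activates the lactone α-carbon, and the azide/amine pair replaces the trifluoroacetyl group by N2 without affecting the two lactone stereocentres.

Step 13
Reactants: 21 tert-butyl 2-diazo-2-{5-[(2S,3S)-4-diazo-3-[(BMB-oxy)methyl]-5-oxooxolan-2-yl]-3-methoxy-2-(BMB-oxy)phenyl}acetate
Product: 23 tert-butyl (2S,3R)-2-BMP-5-[(1R,2S,5S,6S)-2-BMP-8-oxo-3,7-dioxabicyclo[3.3.0]octan-6-yl]-7-methoxy-2,3-dihydro-1-benzofuran-3-carboxylate, via mono-insertion diazolactone 22 (not isolated)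
Conditions: Rh2(R-PTTL)4 (dirhodium tetrakis[N-phthaloyl-(R)-tert-leucinate], 2 mol %), PhMe, slow addition of 21 at −60 °C, then −60 to 23 °C
Reagents that add atoms: none
Why: Proposed new method: two rhodium-carbenoid C–H insertions are run in one operation on a substrate carrying two different diazo groups, which is not established; the closest known reaction types are the Rh2(PTTL)4-catalysed enantioselective insertion of 2-(benzyloxy)aryl diazoacetates to cis-2-aryl-2,3-dihydrobenzofuran-3-carboxylates and the dirhodium carboxylate-catalysed insertion of α-diazo-γ-butyrolactones into benzylic ether C–H bonds to endo-aryl furofuranones. Each diazo carbon loses N2 on divalent rhodium to give an electrophilic carbenoid, which inserts through a concerted, hydride-transfer-like three-centre transition state into the only ArCH2–O C–H bond five atoms away, a bond made hydridic by its oxygen and its electron-rich aryl group. The aryl (donor/acceptor) carbenoid is expected to react first at −60 °C and closes the dihydrofuran ring of the benzofuran by 1,5-insertion (new bond C3–C2; ring O1, C2, C3, C3a, C7a), and on warming the lactone carbenoid closes tetrahydrofuran ring 1 by 1,5-insertion (new bond C1–C2; ring C1, C2, O3, C4, C5), necessarily cis-fused to the lactone. Benzofuran C2 and C3 come out cis because the aryl group of the reacting CH2 sits pseudo-equatorial in the five-membered transition state, away from the ligand wall and on the side of the ester, and their absolute (2S,3R) sense is imposed by the chiral phthalimido carboxylate ligands, the older stereocentres being remote; in the bicycle C1 is fixed by C5 through the cis fusion and C2 takes its aryl group endo (cis to C8) by the same transition-state preference. The step needs site selectivity, cis selectivity in both rings and one facial sense at the benzofuran, which are secured by the single activated C–H bond within 1,5-reach of each carbenoid, by the bulky carboxylate and the low temperature that hold back 1,2-hydride shift of the lactone carbenoid to a butenolide, and by slow addition, which keeps carbenoid and diazo groups of different molecules apart.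

Step 14
Reactants: 23 tert-butyl (2S,3R)-2-BMP-5-[(1R,2S,5S,6S)-2-BMP-8-oxo-3,7-dioxabicyclo[3.3.0]octan-6-yl]-7-methoxy-2,3-dihydro-1-benzofuran-3-carboxylate
Product: 24 tert-butyl (2S,3R)-2-BMP-5-{(S)-hydroxy[(3S,4S,5S)-5-BMP-4-(hydroxymethyl)oxolan-3-yl]methyl}-7-methoxy-2,3-dihydro-1-benzofuran-3-carboxylate
Conditions: LiBH4, THF, 0 to 23 °C; aq NH4Cl
Reagents that add atoms: none
Why: chemoselective hydride reduction, in which LiBH4 opens the lactone to the 1,4-diol while the hindered tert-butyl ester is reduced far more slowly, and no stereocentre is involved.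

Step 15
Reactants: 24 tert-butyl (2S,3R)-2-BMP-5-{(S)-hydroxy[(3S,4S,5S)-5-BMP-4-(hydroxymethyl)oxolan-3-yl]methyl}-7-methoxy-2,3-dihydro-1-benzofuran-3-carboxylate
Product: 26 tert-butyl (2S,3R)-2-BMP-5-[(1S,2S,5S,6S)-6-BMP-3,7-dioxabicyclo[3.3.0]octan-2-yl]-7-methoxy-2,3-dihydro-1-benzofuran-3-carboxylate, via primary mesylate 25 (not isolated)
Conditions: MsCl (1.1 equiv), pyridine, 0 to 23 °C
Reagents that add atoms: methanesulfonyl chloride CS(=O)(=O)Cl (mesyl group in 25 only; none stays in 26)
Why: selective sulfonylation of the primary hydroxyl followed by intramolecular Williamson-type etherification (5-exo-tet SN2 at primary C8 by the benzylic hydroxyl), so the C6–O bond is never broken and the endo aryl group at C6 is retained.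

Step 16
Reactants: 26 tert-butyl (2S,3R)-2-BMP-5-[(1S,2S,5S,6S)-6-BMP-3,7-dioxabicyclo[3.3.0]octan-2-yl]-7-methoxy-2,3-dihydro-1-benzofuran-3-carboxylate
Product: 27 {(2S,3S)-2-BMP-5-[(1S,2S,5S,6S)-6-BMP-3,7-dioxabicyclo[3.3.0]octan-2-yl]-7-methoxy-2,3-dihydro-1-benzofuran-3-yl}methanol
Conditions: LiAlH4, THF, −20 to 0 °C; aqueous basic work-up
Reagents that add atoms: none
Why: LiAlH4 reduction of the ester to the primary alcohol, hydride addition at low temperature outrunning enolisation at C3 so that the cis relationship is kept.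

Step 17
Reactants: 27 {(2S,3S)-2-BMP-5-[(1S,2S,5S,6S)-6-BMP-3,7-dioxabicyclo[3.3.0]octan-2-yl]-7-methoxy-2,3-dihydro-1-benzofuran-3-yl}methanol
Product: 28 4-{(2S,3S)-3-(hydroxymethyl)-5-[(1S,2S,5S,6S)-6-(4-hydroxy-3-methoxyphenyl)-3,7-dioxabicyclo[3.3.0]octan-2-yl]-7-methoxy-2,3-dihydro-1-benzofuran-2-yl}-2-methoxyphenol (target)
Conditions: H2 (1 atm), Pd/C (10 wt %), EtOAc, 23 °C, stopped after two equivalents of H2
Reagents that add atoms: none
Why: catalytic hydrogenolysis of the two aryl benzyl ethers, which are cleaved much faster than the secondary benzylic C–O bonds of the bicycle and the dihydrobenzofuran in a neutral aprotic solvent.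

**Compound list**

1 | 5-bromovanillin | COc1cc(C=O)cc(Br)c1O | starting material
2 | [4-(benzyloxy)-3-methoxyphenyl]methanol | COc1cc(CO)ccc1OCc1ccccc1 | starting material
3 | 3-bromo-4-(BMB-oxy)-5-methoxybenzaldehyde | COc1cc(C=O)cc(Br)c1OCc1ccc(OCc2ccccc2)c(OC)c1 | intermediate
4 | (4S)-4-benzyl-1,3-oxazolidin-2-one | O=C1N[C@@H](Cc2ccccc2)CO1 | starting material
5 | methyl 4-chloro-4-oxobutanoate | COC(=O)CCC(Cl)=O | starting material
6 | lithium (4S)-4-benzyl-2-oxo-1,3-oxazolidin-3-ide | [Li+].O=C1[N-][C@@H](Cc2ccccc2)CO1 | intermediate (not isolated)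
7 | methyl 4-[(4S)-4-benzyl-2-oxo-1,3-oxazolidin-3-yl]-4-oxobutanoate | COC(=O)CCC(=O)N1C(=O)OC[C@@H]1Cc1ccccc1 | intermediate
8 | (3R,4S) anti-aldol adduct, trimethylsilyl ether | COC(=O)C[C@@H](C(=O)N1C(=O)OC[C@@H]1Cc1ccccc1)[C@H](O[Si](C)(C)C)c1cc(OC)c(OCc2ccc(OCc3ccccc3)c(OC)c2)c(Br)c1 | intermediate
9 | (3R,4S) anti-aldol adduct, free hydroxy ester | COC(=O)C[C@@H](C(=O)N1C(=O)OC[C@@H]1Cc1ccccc1)[C@H](O)c1cc(OC)c(OCc2ccc(OCc3ccccc3)c(OC)c2)c(Br)c1 | intermediate (not isolated)
10 | (4S)-4-benzyl-3-{[(2S,3R)-2-ArBr-5-oxooxolan-3-yl]carbonyl}-1,3-oxazolidin-2-one | O=C([C@@H]1CC(=O)O[C@@H]1c1cc(OC)c(OCc2ccc(OCc3ccccc3)c(OC)c2)c(Br)c1)N1C(=O)OC[C@@H]1Cc1ccccc1 | intermediate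
11 | (2S,3R)-2-ArBr-5-oxooxolane-3-carboperoxoic acid | OOC(=O)[C@@H]1CC(=O)O[C@@H]1c1cc(OC)c(OCc2ccc(OCc3ccccc3)c(OC)c2)c(Br)c1 | intermediate (not isolated)
12 | (2S,3R)-2-ArBr-5-oxooxolane-3-carboxylic acid | OC(=O)[C@@H]1CC(=O)O[C@@H]1c1cc(OC)c(OCc2ccc(OCc3ccccc3)c(OC)c2)c(Br)c1 | intermediate
13 | (4S,5S)-5-ArBr-4-(hydroxymethyl)oxolan-2-one | OC[C@@H]1CC(=O)O[C@@H]1c1cc(OC)c(OCc2ccc(OCc3ccccc3)c(OC)c2)c(Br)c1 | intermediate
14 | BMB 2,2,2-trichloroacetimidate | COc1cc(COC(=N)C(Cl)(Cl)Cl)ccc1OCc1ccccc1 | intermediate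
15 | (4S,5S)-5-ArBr-4-[(BMB-oxy)methyl]oxolan-2-one | COc1cc(COC[C@@H]2CC(=O)O[C@@H]2c2cc(OC)c(OCc3ccc(OCc4ccccc4)c(OC)c3)c(Br)c2)ccc1OCc1ccccc1 | intermediate
16 | tert-butyl bromoacetate | CC(C)(C)OC(=O)CBr | starting material
17 | (2-tert-butoxy-2-oxoethyl)zinc bromide | CC(C)(C)OC(=O)C[Zn]Br | intermediate
18 | tert-butyl arylacetate lactone | COc1cc(COC[C@@H]2CC(=O)O[C@@H]2c2cc(OC)c(OCc3ccc(OCc4ccccc4)c(OC)c3)c(CC(=O)OC(C)(C)C)c2)ccc1OCc1ccccc1 | intermediate
19 | tert-butyl aryldiazoacetate lactone | COc1cc(COC[C@@H]2CC(=O)O[C@@H]2c2cc(OC)c(OCc3ccc(OCc4ccccc4)c(OC)c3)c(C(=[N+]=[N-])C(=O)OC(C)(C)C)c2)ccc1OCc1ccccc1 | intermediate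
20 | aryldiazoacetate with α-trifluoroacetyl lactone (epimers at the acylated carbon) | COc1cc(COC[C@@H]2C(C(=O)C(F)(F)F)C(=O)O[C@@H]2c2cc(OC)c(OCc3ccc(OCc4ccccc4)c(OC)c3)c(C(=[N+]=[N-])C(=O)OC(C)(C)C)c2)ccc1OCc1ccccc1 | intermediate (not isolated)
21 | bis-diazo compound (aryldiazoacetate and α-diazo lactone) | COc1cc(COC[C@@H]2C(=[N+]=[N-])C(=O)O[C@@H]2c2cc(OC)c(OCc3ccc(OCc4ccccc4)c(OC)c3)c(C(=[N+]=[N-])C(=O)OC(C)(C)C)c2)ccc1OCc1ccccc1 | intermediate
22 | (2S,3R) cis-dihydrobenzofuran ester carrying the α-diazo lactone | COc1cc(COC[C@@H]2C(=[N+]=[N-])C(=O)O[C@@H]2c2cc(OC)c3c(c2)[C@@H](C(=O)OC(C)(C)C)[C@@H](c2ccc(OCc4ccccc4)c(OC)c2)O3)ccc1OCc1ccccc1 | intermediate (not isolated)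
23 | endo,endo (1R,2S,5S,6S) bicyclic lactone with the (2S,3R) cis-dihydrobenzofuran tert-butyl ester | COc1cc([C@H]2OC[C@@H]3[C@H]2C(=O)O[C@@H]3c2cc(OC)c3c(c2)[C@@H](C(=O)OC(C)(C)C)[C@@H](c2ccc(OCc4ccccc4)c(OC)c2)O3)ccc1OCc1ccccc1 | intermediate
24 | 1,4-diol (all-cis oxolane, (S)-benzylic carbinol) | COc1cc([C@H]2OC[C@H]([C@H]2CO)[C@H](O)c2cc(OC)c3c(c2)[C@@H](C(=O)OC(C)(C)C)[C@@H](c2ccc(OCc4ccccc4)c(OC)c2)O3)ccc1OCc1ccccc1 | intermediate
25 | primary mesylate of diol 24 | COc1cc([C@H]2OC[C@H]([C@H]2COS(C)(=O)=O)[C@H](O)c2cc(OC)c3c(c2)[C@@H](C(=O)OC(C)(C)C)[C@@H](c2ccc(OCc4ccccc4)c(OC)c2)O3)ccc1OCc1ccccc1 | intermediate (not isolated)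
26 | endo,endo (1S,2S,5S,6S) furofuran tert-butyl ester, both phenols as benzyl ethers | COc1cc([C@H]2OC[C@@H]3[C@H]2CO[C@@H]3c2cc(OC)c3c(c2)[C@@H](C(=O)OC(C)(C)C)[C@@H](c2ccc(OCc4ccccc4)c(OC)c2)O3)ccc1OCc1ccccc1 | intermediate
27 | dibenzyl ether of the target (primary alcohol) | COc1cc([C@H]2OC[C@@H]3[C@H]2CO[C@@H]3c2cc(OC)c3c(c2)[C@@H](CO)[C@@H](c2ccc(OCc4ccccc4)c(OC)c2)O3)ccc1OCc1ccccc1 | intermediate
28 | CNP0303197.1 | COc1cc([C@H]2OC[C@@H]3[C@H]2CO[C@@H]3c2cc(OC)c3c(c2)[C@@H](CO)[C@@H](c2ccc(O)c(OC)c2)O3)ccc1O | target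

**Count**

Total steps: 17. Longest linear sequence: 14 steps (steps 1, 3, 4, 5, 6, 8, 10, 11, 12, 13, 14, 15, 16, 17); steps 2, 7 and 9 are side branches.

**Steps most likely to fail**

1. Step 13 (the new method). The two carbenoids may not both follow the 1,5-insertion path under one set of conditions. The lactone carbenoid can divert to 1,2-hydride shift or dimerisation, the endo approach at C2 beside the endo C6 aryl can be slowed, and one chiral catalyst serving both sites can erode cis or facial selectivity. The fallback uses known chemistry and runs the two insertions apart, lactone first. It sets out from bromide 15: LiN(SiMe3)2 and CF3CO2CH2CF3 at −78 °C should give the α-trifluoroacetyl bromo lactone F1, and MsN3/Et3N the α-diazo bromo lactone F2. Rh2(OAc)4 in CH2Cl2 then closes ring 1 to the endo,endo bromo furofuranone F3. Coupling of F3 with 17 under Pd(dba)2/Q-Phos catalysis gives the tert-butyl arylacetate furofuranone F4, and 4-acetamidobenzenesulfonyl azide with DBU the aryldiazoacetate furofuranone F5. Rh2(R-PTTL)4 in toluene at −60 °C closes the cis-dihydrobenzofuran and the sequence returns to the route at 23. The epimerisable benzofuran ester never meets a strong base.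

2. Step 12. The lithium amide or the lactone enolate may attack the aryldiazoacetate at its terminal nitrogen, or acylation of the hindered lactone α-carbon may stall. The fallback sets out from 18, before any diazo group exists. Both acidic sites are deprotonated together with LiN(SiMe3)2 (2.3 equiv) at −78 °C and acylated with CF3CO2CH2CF3 to the bis(trifluoroacetyl) compound F6. One deacylative diazo transfer (MsN3, Et3N, MeCN) then installs both diazo groups and returns to the route at 21.

3. Step 15. Sulfonylation or ionisation at the electron-rich benzylic C6 carbinol would let ring 2 close through a benzylic cation, with drift of the C6 aryl group from endo to exo. The fallback sets out from lactone 23 and never breaks the C6–O7 bond. i-Bu2AlH in CH2Cl2 at −78 °C should reduce the lactone to the lactol F7 while the tert-butyl ester is kept. Et3SiH with BF3·OEt2 at −78 °C then removes the anomeric hydroxyl through the C8 oxocarbenium ion and returns to the route at 26, bypassing steps 14 and 15.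

**Further compounds**

F1 | step 13 | α-trifluoroacetyl bromo lactone | COc1cc(COC[C@@H]2C(C(=O)C(F)(F)F)C(=O)O[C@@H]2c2cc(OC)c(OCc3ccc(OCc4ccccc4)c(OC)c3)c(Br)c2)ccc1OCc1ccccc1
F2 | step 13 | α-diazo bromo lactone | COc1cc(COC[C@@H]2C(=[N+]=[N-])C(=O)O[C@@H]2c2cc(OC)c(OCc3ccc(OCc4ccccc4)c(OC)c3)c(Br)c2)ccc1OCc1ccccc1
F3 | step 13 | endo,endo bromo furofuranone | COc1cc([C@H]2OC[C@@H]3[C@H]2C(=O)O[C@@H]3c2cc(OC)c(OCc3ccc(OCc4ccccc4)c(OC)c3)c(Br)c2)ccc1OCc1ccccc1
F4 | step 13 | tert-butyl arylacetate furofuranone | COc1cc([C@H]2OC[C@@H]3[C@H]2C(=O)O[C@@H]3c2cc(OC)c(OCc3ccc(OCc4ccccc4)c(OC)c3)c(CC(=O)OC(C)(C)C)c2)ccc1OCc1ccccc1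
F5 | step 13 | aryldiazoacetate furofuranone | COc1cc([C@H]2OC[C@@H]3[C@H]2C(=O)O[C@@H]3c2cc(OC)c(OCc3ccc(OCc4ccccc4)c(OC)c3)c(C(=[N+]=[N-])C(=O)OC(C)(C)C)c2)ccc1OCc1ccccc1
F6 | step 12 | bis(trifluoroacetyl) compound | COc1cc(COC[C@@H]2C(C(=O)C(F)(F)F)C(=O)O[C@@H]2c2cc(OC)c(OCc3ccc(OCc4ccccc4)c(OC)c3)c(C(C(=O)C(F)(F)F)C(=O)OC(C)(C)C)c2)ccc1OCc1ccccc1
F7 | step 15 | lactol (anomers) | COc1cc([C@H]2OC[C@@H]3[C@H]2C(O)O[C@@H]3c2cc(OC)c3c(c2)[C@@H](C(=O)OC(C)(C)C)[C@@H](c2ccc(OCc4ccccc4)c(OC)c2)O3)ccc1OCc1ccccc1
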